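**Retrosynthetic overview**
1. Nortopsentin B ⇒ its N,N'-ditosyl derivative. Both indole rings are bought intact, and the imidazole is the only ring built, closed at the end.
2. Imidazole ⇒ α-acylamino ketone + NH3. N3 comes from NH4OAc, which closes N3–C4 and N3–C2.
3. Amide N1–C2 ⇒ 6-bromo-1-tosylindole-3-carboxylic acid + 2-amino-1-(1-tosylindol-3-yl)ethanone hydrochloride.
4. Key C4–C5 bond ⇒ crossed Claisen-type condensation of the enolate of tert-butyl N-(diphenylmethylene)glycinate with 1-tosylindole-3-carbonyl chloride. The ester carbon later leaves as CO2.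
5. Both acids ⇒ indole-3-carbaldehydes (N-tosylation, Pinnick oxidation). The bromo aldehyde ⇒ 6-bromoindole (Vilsmeier–Haack).

Assumption: the target is planar and achiral, with no stereocentre and rapidly interconverting imidazole N–H tautomers, so no enantiocontrol is needed. The single stereocentre that appears in passing (the α-carbon of the β-keto ester intermediates) is racemic and is erased on decarboxylation.

**Step 1**
Reactants: 1 1H-indole-3-carbaldehyde
Product: 2 1-tosyl-1H-indole-3-carbaldehyde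
Conditions: TsCl (1.2 equiv), Et3N (2 equiv), 4-(dimethylamino)pyridine (0.1 equiv), CH2Cl2, 0 °C → rt, 4 h
Reagents that add atoms: p-toluenesulfonyl chloride, Cc1ccc(cc1)S(=O)(=O)Cl
Why: The 3-formyl group acidifies the indole N–H so this N-sulfonylation is fast and clean, and the tosyl group switches off the vinylogous-amide donation that would deaden every later C-3 carbonyl.

**Step 2**
Reactants: 2 1-tosyl-1H-indole-3-carbaldehyde
Product: 3 1-tosyl-1H-indole-3-carboxylic acid
Conditions: NaClO2 (3 equiv), NaH2PO4 (3 equiv), 2-methyl-2-butene (10 equiv), THF/t-BuOH/H2O, rt, 6 h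
Reagents that add atoms: sodium chlorite NaClO2, [Na+].[O-]Cl=O
Why: The Pinnick oxidation takes the aldehyde to the acid in a buffered medium that spares the base-labile N-tosyl group, while the alkene scavenges HOCl before it can chlorinate the ring.

**Step 3**
Reactants: 3 1-tosyl-1H-indole-3-carboxylic acid
Product: 4 1-tosyl-1H-indole-3-carbonyl chloride
Conditions: (COCl)2 (1.5 equiv), cat. DMF, CH2Cl2, 0 °C → rt, 2 h; evaporate, toluene chase, use crude
Reagents that add atoms: oxalyl chloride, O=C(Cl)C(=O)Cl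
Why: DMF-catalysed acid chloride formation gives only gaseous by-products, and the product is non-enolisable and stable enough to be used directly.

**Step 4 (key C–C bond)**
Reactants: 4 1-tosyl-1H-indole-3-carbonyl chloride; 5 tert-butyl N-(diphenylmethylene)glycinate
Product: 7 tert-butyl 2-[(diphenylmethylene)amino]-3-oxo-3-(1-tosyl-1H-indol-3-yl)propanoate (racemic), via lithium enolate 6 (not isolated)
Conditions: 5, LiN(SiMe3)2 (1.0 equiv), THF, −78 °C, 30 min; cannulate into 4 (1.0 equiv) in THF, −78 °C, 1.5 h; AcOH quench, aqueous work-up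
Reagents that add atoms: none
Why: In this crossed Claisen-type condensation the preformed 2-azaallyl-stabilised ester enolate is C-acylated by a non-enolisable acyl donor, with inverse addition at −78 °C keeping the acid chloride in excess so proton transfer to the more acidic product and O-acylation stay minor; the new stereocentre is racemic, labile and removed in step 6.

**Step 5**
Reactants: 7 tert-butyl 2-[(diphenylmethylene)amino]-3-oxo-3-(1-tosyl-1H-indol-3-yl)propanoate
Product: 8 tert-butyl 2-amino-3-oxo-3-(1-tosyl-1H-indol-3-yl)propanoate hydrochloride (racemic)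
Conditions: 1 M aq HCl, THF, rt, 2 h; evaporate, triturate with Et2O
Reagents that add atoms: hydrogen chloride, Cl
Why: Imine hydrolysis of a benzophenone Schiff base is rapid in dilute acid at room temperature while the tert-butyl ester and the sulfonamide survive, and the amine is held as its salt so it cannot self-condense.

**Step 6**
Reactants: 8 tert-butyl 2-amino-3-oxo-3-(1-tosyl-1H-indol-3-yl)propanoate hydrochloride
Product: 10 2-amino-1-(1-tosyl-1H-indol-3-yl)ethan-1-one hydrochloride, via beta-keto acid hydrochloride 9 (not isolated)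
Conditions: 4 M HCl in 1,4-dioxane, rt → 45 °C, 6 h; filter, wash with cold water and Et2O
Reagents that add atoms: none
Why: Acidolysis of the tert-butyl ester gives a β-keto acid that decarboxylates through the usual cyclic transition state, which erases the stereocentre and precipitates the amino ketone as a storable salt.

**Step 7**
Reactants: 11 6-bromo-1H-indole
Product: 13 6-bromo-1H-indole-3-carbaldehyde, via iminium salt 12 (not isolated)
Conditions: POCl3 (1.2 equiv), DMF, 0 → 40 °C, 1 h; then 2 M aq NaOH, 0 → 90 °C, 15 min; filter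
Reagents that add atoms: N,N-dimethylformamide, CN(C)C=O; water, O
Why: Vilsmeier–Haack formylation attacks only C-3, the most nucleophilic indole position, and the aryl bromide is inert.

**Step 8**
Reactants: 13 6-bromo-1H-indole-3-carbaldehyde
Product: 14 6-bromo-1-tosyl-1H-indole-3-carbaldehyde
Conditions: TsCl (1.2 equiv), Et3N (2 equiv), 4-(dimethylamino)pyridine (0.1 equiv), CH2Cl2, 0 °C → rt, 4 h
Reagents that add atoms: p-toluenesulfonyl chloride, Cc1ccc(cc1)S(=O)(=O)Cl
Why: This is the same N-sulfonylation as step 1, and here the tosyl group keeps the later carboxamide carbonyl from behaving as an unreactive vinylogous urea in the ring closure.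

**Step 9**
Reactants: 14 6-bromo-1-tosyl-1H-indole-3-carbaldehyde
Product: 15 6-bromo-1-tosyl-1H-indole-3-carboxylic acid
Conditions: NaClO2 (3 equiv), NaH2PO4 (3 equiv), 2-methyl-2-butene (10 equiv), THF/t-BuOH/H2O, rt, 6 h
Reagents that add atoms: sodium chlorite NaClO2, [Na+].[O-]Cl=O
Why: The Pinnick oxidation is chemoselective for the aldehyde and touches neither the C–Br bond nor the N-tosyl group.

**Step 10**
Reactants: 15 6-bromo-1-tosyl-1H-indole-3-carboxylic acid; 10 2-amino-1-(1-tosyl-1H-indol-3-yl)ethan-1-one hydrochloride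
Product: 17 6-bromo-N-[2-oxo-2-(1-tosyl-1H-indol-3-yl)ethyl]-1-tosyl-1H-indole-3-carboxamide, via benzotriazolyl ester 16 (not isolated)
Conditions: 15, EDC·HCl (1.2 equiv), HOBt (1.2 equiv), DMF, rt, 45 min; then 10, i-Pr2NEt (2.5 equiv, dropwise), 0 °C → rt, 12 h
Reagents that add atoms: none
Why: In this carbodiimide/HOBt amide coupling the active ester is preformed, so the α-amino ketone, freed slowly by the base, is acylated faster than it can dimerise to a dihydropyrazine.

**Step 11**
Reactants: 17 6-bromo-N-[2-oxo-2-(1-tosyl-1H-indol-3-yl)ethyl]-1-tosyl-1H-indole-3-carboxamide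
Product: 19 2-(6-bromo-1-tosyl-1H-indol-3-yl)-4-(1-tosyl-1H-indol-3-yl)-1H-imidazole, via ketimine 18 (not isolated)
Conditions: NH4OAc (30 equiv), AcOH, 120 °C, 8 h
Reagents that add atoms: ammonium acetate, CC(=O)[O-].[NH4+]
Why: In this Davidson-type imidazole synthesis ammonia condenses with the aryl ketone and the new nitrogen closes on the amide carbonyl with loss of two waters, both carbonyls being kept electrophilic by N-tosyl and the large excess of NH4OAc outrunning Robinson–Gabriel closure to the oxazole.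

**Step 12**
Reactants: 19 2-(6-bromo-1-tosyl-1H-indol-3-yl)-4-(1-tosyl-1H-indol-3-yl)-1H-imidazole
Product: 20 nortopsentin B, 2-(6-bromo-1H-indol-3-yl)-4-(1H-indol-3-yl)-1H-imidazole
Conditions: 2 M aq NaOH (10 equiv), 1,4-dioxane, 90 °C, 6 h; then aq NH4Cl, EtOAc extraction
Reagents that add atoms: none
Why: In this basic N-desulfonylation hydroxide attacks sulfur and expels each indolide, the alcohol-free medium avoids alkyl tosylates that could N-alkylate the imidazole, and the aryl bromide is inert.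

**Compound list**
1 | 1H-indole-3-carbaldehyde | O=Cc1c[nH]c2ccccc12 | starting material
2 | 1-tosyl-1H-indole-3-carbaldehyde | Cc1ccc(cc1)S(=O)(=O)n1cc(C=O)c2ccccc12 | intermediate
3 | 1-tosyl-1H-indole-3-carboxylic acid | Cc1ccc(cc1)S(=O)(=O)n1cc(C(=O)O)c2ccccc12 | intermediate
4 | 1-tosyl-1H-indole-3-carbonyl chloride | Cc1ccc(cc1)S(=O)(=O)n1cc(C(=O)Cl)c2ccccc12 | intermediate
5 | tert-butyl N-(diphenylmethylene)glycinate | CC(C)(C)OC(=O)CN=C(c1ccccc1)c1ccccc1 | starting material
6 | lithium 1-tert-butoxy-2-[(diphenylmethylene)amino]ethen-1-olate | [Li+].CC(C)(C)OC([O-])=CN=C(c1ccccc1)c1ccccc1 | intermediate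
7 | tert-butyl 2-[(diphenylmethylene)amino]-3-oxo-3-(1-tosyl-1H-indol-3-yl)propanoate (racemic) | CC(C)(C)OC(=O)C(N=C(c1ccccc1)c1ccccc1)C(=O)c1cn(S(=O)(=O)c2ccc(C)cc2)c2ccccc12 | intermediate
8 | tert-butyl 2-amino-3-oxo-3-(1-tosyl-1H-indol-3-yl)propanoate hydrochloride (racemic) | Cl.CC(C)(C)OC(=O)C(N)C(=O)c1cn(S(=O)(=O)c2ccc(C)cc2)c2ccccc12 | intermediate
9 | 2-amino-3-oxo-3-(1-tosyl-1H-indol-3-yl)propanoic acid hydrochloride (racemic) | Cl.NC(C(=O)O)C(=O)c1cn(S(=O)(=O)c2ccc(C)cc2)c2ccccc12 | intermediate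
10 | 2-amino-1-(1-tosyl-1H-indol-3-yl)ethan-1-one hydrochloride | Cl.NCC(=O)c1cn(S(=O)(=O)c2ccc(C)cc2)c2ccccc12 | intermediate
11 | 6-bromo-1H-indole | Brc1ccc2cc[nH]c2c1 | starting material
12 | [(6-bromo-1H-indol-3-yl)methylidene]dimethylammonium dichlorophosphate | C[N+](C)=Cc1c[nH]c2cc(Br)ccc12.[O-]P(=O)(Cl)Cl | intermediate
13 | 6-bromo-1H-indole-3-carbaldehyde | O=Cc1c[nH]c2cc(Br)ccc12 | intermediate
14 | 6-bromo-1-tosyl-1H-indole-3-carbaldehyde | Cc1ccc(cc1)S(=O)(=O)n1cc(C=O)c2ccc(Br)cc12 | intermediate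
15 | 6-bromo-1-tosyl-1H-indole-3-carboxylic acid | Cc1ccc(cc1)S(=O)(=O)n1cc(C(=O)O)c2ccc(Br)cc12 | intermediate
16 | 1H-benzotriazol-1-yl 6-bromo-1-tosyl-1H-indole-3-carboxylate | Cc1ccc(cc1)S(=O)(=O)n1cc(C(=O)On2nnc3ccccc32)c2ccc(Br)cc12 | intermediate
17 | 6-bromo-N-[2-oxo-2-(1-tosyl-1H-indol-3-yl)ethyl]-1-tosyl-1H-indole-3-carboxamide | Cc1ccc(cc1)S(=O)(=O)n1cc(C(=O)NCC(=O)c2cn(S(=O)(=O)c3ccc(C)cc3)c3ccccc23)c2ccc(Br)cc12 | intermediate
18 | 6-bromo-N-[2-imino-2-(1-tosyl-1H-indol-3-yl)ethyl]-1-tosyl-1H-indole-3-carboxamide | Cc1ccc(cc1)S(=O)(=O)n1cc(C(=O)NCC(=N)c2cn(S(=O)(=O)c3ccc(C)cc3)c3ccccc23)c2ccc(Br)cc12 | intermediate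
19 | 2-(6-bromo-1-tosyl-1H-indol-3-yl)-4-(1-tosyl-1H-indol-3-yl)-1H-imidazole | Cc1ccc(cc1)S(=O)(=O)n1cc(-c2nc(c[nH]2)-c2cn(S(=O)(=O)c3ccc(C)cc3)c3ccccc23)c2ccc(Br)cc12 | intermediate
20 | nortopsentin B | Brc1ccc2c(-c3nc(-c4c[nH]c5ccccc45)c[nH]3)c[nH]c2c1 | target

**Totals**
Total step count: 12.
Longest linear sequence: 9 steps (1–6, then 10–12). The bromoindole branch (7–9) joins at step 10.

**Three steps most likely to fail**

Step 4 (Claisen-type acylation).
- Risk: product 7 is more acidic than 5, so it can quench enolate 6 and cap the conversion, and O-acylation or double acylation may intrude.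
- Fallback: it sets out from 4 and comes back at 10.
- Acid chloride 4 is stirred with methyl isocyanoacetate and Et3N in THF (0 °C → rt). C-acylation of the isocyanoacetate anion is followed at once by closure of the enolate oxygen on the isocyanide carbon. This gives methyl 5-(1-tosyl-1H-indol-3-yl)-1,3-oxazole-4-carboxylate F1, in which the troublesome acidic proton no longer exists.
- Refluxing F1 in 6 M aq HCl/dioxane opens the oxazole, hydrolyses the formamide and the ester, and decarboxylates. This delivers 10 directly.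

Step 10 (amide coupling of the free α-amino ketone).
- Risk: the liberated amino ketone may dimerise to the dihydropyrazine or pyrazine faster than it is acylated.
- Fallback: it sets out from 2 and comes back at 17, carrying the ketone as an alcohol until the nitrogen is acylated.
- A Henry reaction of 2 with MeNO2 (cat. i-Pr2NEt, THF, 0 °C) gives 2-nitro-1-(1-tosyl-1H-indol-3-yl)ethan-1-ol F2.
- Hydrogenation (H2, 10% Pd/C, MeOH) gives 2-amino-1-(1-tosyl-1H-indol-3-yl)ethan-1-ol F3, which cannot self-condense.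
- EDC·HCl/HOBt coupling of F3 with 15 (through 16) gives 6-bromo-N-[2-hydroxy-2-(1-tosyl-1H-indol-3-yl)ethyl]-1-tosyl-1H-indole-3-carboxamide F4.
- Dess–Martin periodinane in CH2Cl2 oxidises the carbinol of F4 to 17.

Step 11 (imidazole closure).
- Risk: oxazole formation may compete, attack on the amide carbonyl may be sluggish, and tosyl may be lost early. Partly detosylated imidazole is harmless, because step 12 converges it to 20.
- Fallback: it sets out from 13 and 10 and comes back at 20, replacing the amide by a more electrophilic imidate.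
- Aldehyde 13 with NH2OH·HCl and HCO2Na in refluxing HCO2H passes through 6-bromo-1H-indole-3-carbaldehyde oxime F5 to 6-bromo-1H-indole-3-carbonitrile F6.
- A Pinner reaction (HCl gas, MeOH, dioxane, 0 °C) gives methyl 6-bromo-1H-indole-3-carboximidate hydrochloride F7.
- F7 and 10 with Et3N (2 equiv) in MeOH (rt, then 65 °C) form 6-bromo-N-[2-oxo-2-(1-tosyl-1H-indol-3-yl)ethyl]-1H-indole-3-carboximidamide F8.
- The free amidine nitrogen of F8 closes on the activated ketone and dehydrates to 2-(6-bromo-1H-indol-3-yl)-4-(1-tosyl-1H-indol-3-yl)-1H-imidazole F9.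
- Aqueous NaOH/dioxane at 90 °C converts F9 into 20.

**Further compounds**
F1 | step 4 | methyl 5-(1-tosyl-1H-indol-3-yl)-1,3-oxazole-4-carboxylate | COC(=O)c1ncoc1-c1cn(S(=O)(=O)c2ccc(C)cc2)c2ccccc12
F2 | step 10 | 2-nitro-1-(1-tosyl-1H-indol-3-yl)ethan-1-ol (racemic) | OC(C[N+](=O)[O-])c1cn(S(=O)(=O)c2ccc(C)cc2)c2ccccc12
F3 | step 10 | 2-amino-1-(1-tosyl-1H-indol-3-yl)ethan-1-ol (racemic) | NCC(O)c1cn(S(=O)(=O)c2ccc(C)cc2)c2ccccc12
F4 | step 10 | 6-bromo-N-[2-hydroxy-2-(1-tosyl-1H-indol-3-yl)ethyl]-1-tosyl-1H-indole-3-carboxamide (racemic) | Cc1ccc(cc1)S(=O)(=O)n1cc(C(=O)NCC(O)c2cn(S(=O)(=O)c3ccc(C)cc3)c3ccccc23)c2ccc(Br)cc12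
F5 | step 11 | 6-bromo-1H-indole-3-carbaldehyde oxime (E/Z mixture) | ON=Cc1c[nH]c2cc(Br)ccc12
F6 | step 11 | 6-bromo-1H-indole-3-carbonitrile | N#Cc1c[nH]c2cc(Br)ccc12
F7 | step 11 | methyl 6-bromo-1H-indole-3-carboximidate hydrochloride | Cl.COC(=N)c1c[nH]c2cc(Br)ccc12
F8 | step 11 | 6-bromo-N-[2-oxo-2-(1-tosyl-1H-indol-3-yl)ethyl]-1H-indole-3-carboximidamide | N=C(NCC(=O)c1cn(S(=O)(=O)c2ccc(C)cc2)c2ccccc12)c1c[nH]c2cc(Br)ccc12
F9 | step 11 | 2-(6-bromo-1H-indol-3-yl)-4-(1-tosyl-1H-indol-3-yl)-1H-imidazole | Cc1ccc(cc1)S(=O)(=O)n1cc(-c2c[nH]c(n2)-c2c[nH]c3cc(Br)ccc23)c2ccccc12
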